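**Plan**

- Numbering: ring A is the tetronic acid (O1, C2–C5), the chain runs from C6 (exocyclic CH) to C18, and ring B is the furan on C18.
- Cuts, in retrosynthetic order: C5=C6 (tetronate aldol–dehydration), C18–furan (B-alkyl Suzuki), C9–C10 (copper-catalysed allylic coupling after oxidation of the E-methyl) and C14–C15 (1,2-metallate rearrangement).
- Enabling feature: C15 is a tertiary carbinol carrying CH3 and two CH2 arms (C14, C16) that first differ at C12 versus C18, so it is made by stereospecific carbon migration onto an already resolved methyl carbinol, not by face-selective ketone addition.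
- Forward order: C14–C15 first (C11–C18 dienol), then C10 oxygenation, C9–C10 union with a C6–C9 Grignard reagent, furan ring B attached at C18, and ring A attached last at C6; neither ring is formed in the route, both are bought.
- Stereochemistry: C15 comes from (R)-pent-4-en-2-ol (Mitsunobu inversion, then retention, retention, inversion, retention). C7 comes from (R)-3-bromo-2-methylpropan-1-ol and is never touched. The 11E alkene comes from the SeO2 oxidation and the 5Z alkene from the elimination.

Key step: step 3

Remark: the target is read as the 4-hydroxy tautomer with (5Z,7S,11E,15S) configuration; the C15 descriptor of some intermediates reads R because of changed substituent ranking, while the spatial arrangement stays the same throughout.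

**Route**

Step 1
Reactants: 1 (R)-pent-4-en-2-ol; 2 2,4,6-triisopropylbenzoic acid
Product: 3 (S)-pent-4-en-2-yl 2,4,6-triisopropylbenzoate
Conditions: PPh3, DIAD, THF, 0 °C to rt
Reagents that add atoms: none
Why: Mitsunobu esterification displaces the oxyphosphonium of the unhindered secondary carbinol by the carboxylate in an SN2 step, so the (R)-alcohol should give the (S)-ester with inversion, the hindered acid reacting only through its oxygen.

Step 2
Reactants: 4 5-bromo-2-methylpent-2-ene
Product: 7 5,5-dimethyl-2-(4-methylpent-3-en-1-yl)-1,3,2-dioxaborinane, via Grignard reagent 5 (not isolated), via boronic acid 6 (not isolated)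
Conditions: Mg, THF, rt; B(OMe)3, −78 °C to rt; aq. HCl; neopentyl glycol, MgSO4, pentane, rt
Reagents that add atoms: trimethyl borate COB(OC)OC; neopentyl glycol OCC(C)(C)CO
Why: Magnesium insertion into the primary homoallylic bromide, capture by the borate and condensation of the boronic acid with the 1,3-diol (Grignard borylation–esterification) should give the unhindered six-membered boronic ester that suits step 3.

Step 3
Reactants: 3 (S)-pent-4-en-2-yl 2,4,6-triisopropylbenzoate; 7 5,5-dimethyl-2-(4-methylpent-3-en-1-yl)-1,3,2-dioxaborinane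
Product: 11 (R)-4,8-dimethylnona-1,7-dien-4-ol, via α-lithiated benzoate 8 (not isolated), via boronate complex 9 (not isolated), via tertiary boronic ester 10 (not isolated)
Conditions: sBuLi, TMEDA, CPME, −60 °C; then 7, −60 to 50 °C; then H2O2, aq. NaOH, THF, 0 °C to rt
Reagents that add atoms: hydrogen peroxide OO
Why: The benzoate carbonyl directs sBuLi/TMEDA to the carbinol C15–H (complex-induced proximity), giving the configurationally stable, dipole-stabilised α-oxy organolithium 8 with retention, and boronic ester 7 captures it on the same face to give boronate complex 9. On warming, the C14 methylene migrates from boron to C15 antiperiplanar to the departing triisopropylbenzoate (inversion at C15), and oxidation of the C–B bond of 10 proceeds with retention, so the C14–C15 bond and the C15 hydroxyl are installed in one flask. The closest known reaction type is the lithiation–borylation (Matteson-type 1,2-metallate rearrangement) of secondary dialkyl 2,4,6-triisopropylbenzoates with neopentyl glycol boronic esters, followed by oxidation to tertiary alcohols. No ring is closed. The only new stereocentre, C15, is controlled solely by the (S)-carbinol of 3 through the retention, retention, inversion, retention sequence, which places methyl, hydroxyl, the C14 arm and the C16 arm as in the (15S)-target (11 is named R only because allyl outranks the C14 arm). The step needs α-lithiation in preference to removal of the allylic C16 hydrogens, and 1,2-shift in preference to reversal of the complex; the lithium–carbonyl chelate at −60 °C should secure the first, and the unhindered primary neopentyl glycol ester with warming to 50 °C the second.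

Step 4
Reactants: 11 (R)-4,8-dimethylnona-1,7-dien-4-ol
Product: 12 triethyl{[(R)-4,8-dimethylnona-1,7-dien-4-yl]oxy}silane
Conditions: TESOTf, 2,6-lutidine, CH2Cl2, −78 to 0 °C
Reagents that add atoms: triethylsilyl trifluoromethanesulfonate CC[Si](CC)(CC)OS(=O)(=O)C(F)(F)F
Why: Silyl triflate with 2,6-lutidine is the standard silyl ether formation for a hindered tertiary alcohol, and the ether keeps the C15 oxygen from cyclising onto the allylic bromide of step 6 or quenching the Grignard reagent of step 10.

Step 5
Reactants: 12 triethyl{[(R)-4,8-dimethylnona-1,7-dien-4-yl]oxy}silane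
Product: 13 (2E,6R)-2,6-dimethyl-6-[(triethylsilyl)oxy]nona-2,8-dien-1-ol
Conditions: SeO2 (cat.), tBuOOH, CH2Cl2, 0 °C to rt
Reagents that add atoms: selenium dioxide O=[Se]=O; tert-butyl hydroperoxide CC(C)(C)OO
Why: Riley allylic oxidation (ene reaction, then [2,3]-sigmatropic shift) attacks the electron-rich trisubstituted alkene in preference to the vinyl group and oxidises the methyl trans to the chain, which should give the (E)-allylic alcohol and so fixes the C11=C12 geometry.

Step 6
Reactants: 13 (2E,6R)-2,6-dimethyl-6-[(triethylsilyl)oxy]nona-2,8-dien-1-ol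
Product: 14 {[(4R,7E)-9-bromo-4,8-dimethylnona-1,7-dien-4-yl]oxy}triethylsilane
Conditions: CBr4, PPh3, CH2Cl2, 0 °C
Reagents that add atoms: carbon tetrabromide BrC(Br)(Br)Br
Why: Appel bromination replaces the primary allylic hydroxyl by SN2 displacement of the oxyphosphonium under neutral conditions, which should leave the alkene geometry, the silyl ether and the vinyl group unchanged.

Step 7
Reactants: 15 (R)-3-bromo-2-methylpropan-1-ol
Product: 16 (R)-(3-bromo-2-methylpropoxy)(tert-butyl)dimethylsilane
Conditions: TBSCl, imidazole, DMF, rt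
Reagents that add atoms: tert-butyldimethylsilyl chloride CC(C)(C)[Si](C)(C)Cl
Why: Imidazole-promoted silylation of a primary alcohol is routine and touches neither the stereocentre nor the bromide.

Step 8
Reactants: 16 (R)-(3-bromo-2-methylpropoxy)(tert-butyl)dimethylsilane
Product: 18 (S)-4-[(tert-butyldimethylsilyl)oxy]-3-methylbutan-1-ol, via Grignard reagent 17 (not isolated)
Conditions: Mg, THF, reflux; then (CH2O)n, 0 °C to reflux; aq. NH4Cl
Reagents that add atoms: formaldehyde (as paraformaldehyde) C=O
Why: The Grignard reagent of this β-branched bromide is a well-behaved nucleophile, and its addition to formaldehyde (Grignard hydroxymethylation) adds the C9 carbon without involving the C7 stereocentre.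

Step 9
Reactants: 18 (S)-4-[(tert-butyldimethylsilyl)oxy]-3-methylbutan-1-ol
Product: 19 (S)-(4-bromo-2-methylbutoxy)(tert-butyl)dimethylsilane
Conditions: CBr4, PPh3, CH2Cl2, 0 °C
Reagents that add atoms: carbon tetrabromide BrC(Br)(Br)Br
Why: Appel bromination of the unhindered primary alcohol gives the bromide for the second Grignard reagent, the silyl ether being stable to the neutral conditions.

Step 10
Reactants: 19 (S)-(4-bromo-2-methylbutoxy)(tert-butyl)dimethylsilane; 14 {[(4R,7E)-9-bromo-4,8-dimethylnona-1,7-dien-4-yl]oxy}triethylsilane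
Product: 21 tert-butyldimethyl{[(2S,6E,10R)-2,6,10-trimethyl-10-[(triethylsilyl)oxy]trideca-6,12-dien-1-yl]oxy}silane, via Grignard reagent 20 (not isolated)
Conditions: 19, Mg, THF; then 14, Li2CuCl4 (cat.), THF, −78 to 0 °C
Reagents that add atoms: none
Why: Li2CuCl4-catalysed coupling of a primary alkyl Grignard reagent with a primary allylic bromide (Kochi–Schlosser-type cross-coupling) should form C9–C10 by direct substitution at the CH2 terminus with the E geometry kept, and neither silyl ether nor the vinyl group interferes.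

Step 11
Reactants: 21 tert-butyldimethyl{[(2S,6E,10R)-2,6,10-trimethyl-10-[(triethylsilyl)oxy]trideca-6,12-dien-1-yl]oxy}silane; 22 3-bromofuran
Product: 24 tert-butyl{[(2S,6E,10S)-13-(furan-3-yl)-2,6,10-trimethyl-10-[(triethylsilyl)oxy]tridec-6-en-1-yl]oxy}dimethylsilane, via B-alkyl-9-BBN borane 23 (not isolated)
Conditions: 9-BBN, THF, 0 °C to rt; then 22, Pd(dppf)Cl2, aq. K3PO4, DMF, 50 °C
Reagents that add atoms: none
Why: 9-BBN adds to the terminus of the monosubstituted C17=C18 alkene far faster than to the trisubstituted alkene, and the primary alkyl borane should transfer to 3-bromofuran in a B-alkyl Suzuki–Miyaura coupling through zerovalent palladium formed from the precatalyst.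

Step 12
Reactants: 24 tert-butyl{[(2S,6E,10S)-13-(furan-3-yl)-2,6,10-trimethyl-10-[(triethylsilyl)oxy]tridec-6-en-1-yl]oxy}dimethylsilane
Product: 25 (2S,6E,10S)-13-(furan-3-yl)-2,6,10-trimethyltridec-6-ene-1,10-diol
Conditions: TBAF, THF, rt
Reagents that add atoms: none
Why: Fluoride-mediated desilylation removes the primary and the tertiary silyl ether in one operation under non-acidic conditions that spare the furan and the bishomoallylic tertiary alcohol.

Step 13
Reactants: 25 (2S,6E,10S)-13-(furan-3-yl)-2,6,10-trimethyltridec-6-ene-1,10-diol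
Product: 26 (2S,6E,10S)-13-(furan-3-yl)-10-hydroxy-2,6,10-trimethyltridec-6-enal
Conditions: DMP, NaHCO3, CH2Cl2, 0 °C to rt
Reagents that add atoms: none
Why: Dess–Martin oxidation converts the primary alcohol to the aldehyde under buffered conditions that should not epimerise C7, while the tertiary hydroxyl cannot be oxidised and the furan is inert.

Step 14
Reactants: 27 3-methyltetronic acid (4-hydroxy-3-methylfuran-2(5H)-one)
Product: 28 4-methoxy-3-methylfuran-2(5H)-one
Conditions: Me2SO4, K2CO3, acetone, reflux
Reagents that add atoms: dimethyl sulfate COS(=O)(=O)OC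
Why: O-Alkylation of the vinylogous acid with dimethyl sulfate (Williamson-type etherification) gives the 4-methoxybutenolide, which masks the acidic enol so that C5 is the site deprotonated in step 15.

Step 15
Reactants: 26 (2S,6E,10S)-13-(furan-3-yl)-10-hydroxy-2,6,10-trimethyltridec-6-enal; 28 4-methoxy-3-methylfuran-2(5H)-one
Product: 30 5-[(2S,6E,10S)-13-(furan-3-yl)-1,10-dihydroxy-2,6,10-trimethyltridec-6-en-1-yl]-4-methoxy-3-methylfuran-2(5H)-one (epimers at ring C5 and side-chain C1), via lithiated tetronate 29 (not isolated)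
Conditions: LiN(iPr)2, 28 (2.5 equiv), THF, −78 °C; then 26, −78 °C; aq. NH4Cl
Reagents that add atoms: none
Why: C5 deprotonation gives the aromatic 2-oxidofuran, whose addition to the aldehyde at −78 °C (aldol addition of a lithiated tetronate) should form C5–C6 before C7 can epimerise, the excess anion covering the C15 hydroxyl and the two new carbinol centres being left uncontrolled because step 16 removes both.

Step 16
Reactants: 30 5-[(2S,6E,10S)-13-(furan-3-yl)-1,10-dihydroxy-2,6,10-trimethyltridec-6-en-1-yl]-4-methoxy-3-methylfuran-2(5H)-one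
Product: 32 (Z)-5-[(2S,6E,10S)-13-(furan-3-yl)-10-hydroxy-2,6,10-trimethyltridec-6-en-1-ylidene]-4-methoxy-3-methylfuran-2(5H)-one, via C6 acetate 31 (not isolated)
Conditions: Ac2O, Et3N, DMAP (cat.), CH2Cl2, 0 °C; then DBU, rt
Reagents that add atoms: none
Why: Selective acetylation of the secondary C6 hydroxyl (the tertiary C15 hydroxyl reacts far more slowly at 0 °C) followed by DBU-induced E1cB elimination through the C5 dienolate should give the conjugated ylidene tetronate, the Z isomer being favoured because it keeps the C7 branch away from the C4 methoxy group.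

Step 17
Reactants: 32 (Z)-5-[(2S,6E,10S)-13-(furan-3-yl)-10-hydroxy-2,6,10-trimethyltridec-6-en-1-ylidene]-4-methoxy-3-methylfuran-2(5H)-one
Product: 33 (Z)-5-[(2S,6E,10S)-13-(furan-3-yl)-10-hydroxy-2,6,10-trimethyltridec-6-en-1-ylidene]-4-hydroxy-3-methylfuran-2(5H)-one (target)
Conditions: n-PrSLi, HMPA, rt; then cold dilute HCl to pH 3
Reagents that add atoms: none
Why: SN2 attack of the soft thiolate on the methyl group of the enol ether (nucleophilic O-demethylation) should release the tetronic acid without touching the furan, the alkenes or either stereocentre.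

**Compound list**

1 | (R)-pent-4-en-2-ol | C[C@@H](O)CC=C | starting material
2 | 2,4,6-triisopropylbenzoic acid | OC(=O)c1c(C(C)C)cc(C(C)C)cc1C(C)C | starting material
3 | (S)-pent-4-en-2-yl 2,4,6-triisopropylbenzoate | C[C@H](OC(=O)c1c(C(C)C)cc(C(C)C)cc1C(C)C)CC=C | intermediate
4 | 5-bromo-2-methylpent-2-ene | CC(C)=CCCBr | starting material
5 | (4-methylpent-3-en-1-yl)magnesium bromide | CC(C)=CCC[Mg]Br | intermediate
6 | (4-methylpent-3-en-1-yl)boronic acid | CC(C)=CCCB(O)O | intermediate
7 | 5,5-dimethyl-2-(4-methylpent-3-en-1-yl)-1,3,2-dioxaborinane | CC(C)=CCCB1OCC(C)(C)CO1 | intermediate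
8 | (S)-2-lithiopent-4-en-2-yl 2,4,6-triisopropylbenzoate | C[C@]([Li])(OC(=O)c1c(C(C)C)cc(C(C)C)cc1C(C)C)CC=C | intermediate
9 | lithium boronate complex of 8 and 7 (boron on C15 with retention) | [Li+].C[C@]([B-]1(CCC=C(C)C)OCC(C)(C)CO1)(OC(=O)c1c(C(C)C)cc(C(C)C)cc1C(C)C)CC=C | intermediate
10 | 2-[(S)-4,8-dimethylnona-1,7-dien-4-yl]-5,5-dimethyl-1,3,2-dioxaborinane | C[C@@](B1OCC(C)(C)CO1)(CCC=C(C)C)CC=C | intermediate
11 | (R)-4,8-dimethylnona-1,7-dien-4-ol | CC(C)=CCC[C@@](C)(O)CC=C | intermediate
12 | triethyl{[(R)-4,8-dimethylnona-1,7-dien-4-yl]oxy}silane | CC(C)=CCC[C@@](C)(O[Si](CC)(CC)CC)CC=C | intermediate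
13 | (2E,6R)-2,6-dimethyl-6-[(triethylsilyl)oxy]nona-2,8-dien-1-ol | OC/C(C)=C/CC[C@@](C)(O[Si](CC)(CC)CC)CC=C | intermediate
14 | {[(4R,7E)-9-bromo-4,8-dimethylnona-1,7-dien-4-yl]oxy}triethylsilane | BrC/C(C)=C/CC[C@@](C)(O[Si](CC)(CC)CC)CC=C | intermediate
15 | (R)-3-bromo-2-methylpropan-1-ol | OC[C@@H](C)CBr | starting material
16 | (R)-(3-bromo-2-methylpropoxy)(tert-butyl)dimethylsilane | CC(C)(C)[Si](C)(C)OC[C@@H](C)CBr | intermediate
17 | (R)-{3-[(tert-butyldimethylsilyl)oxy]-2-methylpropyl}magnesium bromide | CC(C)(C)[Si](C)(C)OC[C@@H](C)C[Mg]Br | intermediate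
18 | (S)-4-[(tert-butyldimethylsilyl)oxy]-3-methylbutan-1-ol | CC(C)(C)[Si](C)(C)OC[C@@H](C)CCO | intermediate
19 | (S)-(4-bromo-2-methylbutoxy)(tert-butyl)dimethylsilane | CC(C)(C)[Si](C)(C)OC[C@@H](C)CCBr | intermediate
20 | (S)-{4-[(tert-butyldimethylsilyl)oxy]-3-methylbutyl}magnesium bromide | CC(C)(C)[Si](C)(C)OC[C@@H](C)CC[Mg]Br | intermediate
21 | tert-butyldimethyl{[(2S,6E,10R)-2,6,10-trimethyl-10-[(triethylsilyl)oxy]trideca-6,12-dien-1-yl]oxy}silane | CC(C)(C)[Si](C)(C)OC[C@@H](C)CCC/C(C)=C/CC[C@@](C)(O[Si](CC)(CC)CC)CC=C | intermediate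
22 | 3-bromofuran | Brc1ccoc1 | starting material
23 | 9-[(4S,8E,12S)-13-[(tert-butyldimethylsilyl)oxy]-4,8,12-trimethyl-4-[(triethylsilyl)oxy]tridec-8-en-1-yl]-9-borabicyclo[3.3.1]nonane | CC(C)(C)[Si](C)(C)OC[C@@H](C)CCC/C(C)=C/CC[C@@](C)(O[Si](CC)(CC)CC)CCCB1C2CCCC1CCC2 | intermediate
24 | tert-butyl{[(2S,6E,10S)-13-(furan-3-yl)-2,6,10-trimethyl-10-[(triethylsilyl)oxy]tridec-6-en-1-yl]oxy}dimethylsilane | CC(C)(C)[Si](C)(C)OC[C@@H](C)CCC/C(C)=C/CC[C@@](C)(O[Si](CC)(CC)CC)CCCc1ccoc1 | intermediate
25 | (2S,6E,10S)-13-(furan-3-yl)-2,6,10-trimethyltridec-6-ene-1,10-diol | OC[C@@H](C)CCC/C(C)=C/CC[C@@](C)(O)CCCc1ccoc1 | intermediate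
26 | (2S,6E,10S)-13-(furan-3-yl)-10-hydroxy-2,6,10-trimethyltridec-6-enal | O=C[C@@H](C)CCC/C(C)=C/CC[C@@](C)(O)CCCc1ccoc1 | intermediate
27 | 3-methyltetronic acid (4-hydroxy-3-methylfuran-2(5H)-one) | CC1=C(O)COC1=O | starting material
28 | 4-methoxy-3-methylfuran-2(5H)-one | CC1=C(OC)COC1=O | intermediate
29 | lithium 4-methoxy-3-methylfuran-2-olate (C5-lithiated 28) | [Li+].[O-]c1occ(OC)c1C | intermediate
30 | 5-[(2S,6E,10S)-13-(furan-3-yl)-1,10-dihydroxy-2,6,10-trimethyltridec-6-en-1-yl]-4-methoxy-3-methylfuran-2(5H)-one, epimers at ring C5 and side-chain C1 | CC1=C(OC)C(C(O)[C@@H](C)CCC/C(C)=C/CC[C@@](C)(O)CCCc2ccoc2)OC1=O | intermediate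
31 | side-chain C1 acetate of 30 (same epimer mixture) | CC1=C(OC)C(C(OC(C)=O)[C@@H](C)CCC/C(C)=C/CC[C@@](C)(O)CCCc2ccoc2)OC1=O | intermediate
32 | (Z)-5-[(2S,6E,10S)-13-(furan-3-yl)-10-hydroxy-2,6,10-trimethyltridec-6-en-1-ylidene]-4-methoxy-3-methylfuran-2(5H)-one | CC1=C(OC)/C(=C/[C@@H](C)CCC/C(C)=C/CC[C@@](C)(O)CCCc2ccoc2)OC1=O | intermediate
33 | (Z)-5-[(2S,6E,10S)-13-(furan-3-yl)-10-hydroxy-2,6,10-trimethyltridec-6-en-1-ylidene]-4-hydroxy-3-methylfuran-2(5H)-one | CC1=C(O)/C(=C/[C@@H](C)CCC/C(C)=C/CC[C@@](C)(O)CCCc2ccoc2)OC1=O | target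

**Step count and risks**

Total steps: 17. Longest linear sequence: 12 steps (1 → 3 → 11 → 12 → 13 → 14 → 21 → 24 → 25 → 26 → 30 → 32 → 33).

Steps most likely to fail:

Step 3. Removal of the allylic C16 hydrogens may compete with carbinol lithiation and lead to loss of benzoate, and the crowded boronate complex may revert to its components instead of rearranging. The fallback drops the boron chemistry and sets out from 4. Its Grignard reagent 5 would be acylated with N-methoxy-N-methylacetamide to give 6-methylhept-5-en-2-one F1. F1 would then undergo diol-catalysed enantioselective allylboration (allyldiisopropoxyborane, catalytic 3,3′-dibromo-BINOL, the catalyst enantiomer chosen to deliver the R carbinol). This comes back to the route at 11. It relies on catalyst control and not on stereospecific transfer, so lower enantiomeric purity would have to be accepted or upgraded.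

Step 10. Copper-mediated attack at C12 (allylic transposition) instead of C10, or loss of the E geometry through an equilibrating allyl-copper species, would give isomers that are hard to separate. The fallback replaces the organometallic coupling by sulfone alkylation and sets out from 19. Displacement with NaSO2Ph in DMF would give (S)-tert-butyldimethyl[2-methyl-4-(phenylsulfonyl)butoxy]silane F2. Its lithio derivative (nBuLi, THF, −78 °C) would alkylate bromide 14 at the CH2 terminus to give tert-butyldimethyl{[(2S,6E,10R)-2,6,10-trimethyl-4-(phenylsulfonyl)-10-[(triethylsilyl)oxy]trideca-6,12-dien-1-yl]oxy}silane F3 as a C4 epimer mixture. Reductive desulfonylation with Na(Hg) and Na2HPO4 in MeOH/THF comes back to the route at 21.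

Step 5. Incomplete conversion, over-oxidation to the enal and competing oxidation at the C13 methylene may erode the return of the allylic alcohol. The fallback builds the E-alkene by olefination and sets out from 12. Epoxidation of the trisubstituted alkene with mCPBA would give triethyl{[(4R)-6-(3,3-dimethyloxiran-2-yl)-4-methylhex-1-en-4-yl]oxy}silane F4. Cleavage with H5IO6 would give (R)-4-methyl-4-[(triethylsilyl)oxy]hept-6-enal F5. Wittig reaction with Ph3P=C(CH3)CO2Et would give ethyl (2E,6R)-2,6-dimethyl-6-[(triethylsilyl)oxy]nona-2,8-dienoate F6. Reduction with iBu2AlH at −78 °C comes back to the route at 13.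

**Further compounds**

F1 | step 3 | 6-methylhept-5-en-2-one | CC(=O)CCC=C(C)C
F2 | step 10 | (S)-tert-butyldimethyl[2-methyl-4-(phenylsulfonyl)butoxy]silane | CC(C)(C)[Si](C)(C)OC[C@@H](C)CCS(=O)(=O)c1ccccc1
F3 | step 10 | tert-butyldimethyl{[(2S,6E,10R)-2,6,10-trimethyl-4-(phenylsulfonyl)-10-[(triethylsilyl)oxy]trideca-6,12-dien-1-yl]oxy}silane (C4 epimers) | CC(C)(C)[Si](C)(C)OC[C@@H](C)CC(S(=O)(=O)c1ccccc1)C/C(C)=C/CC[C@@](C)(O[Si](CC)(CC)CC)CC=C
F4 | step 5 | triethyl{[(4R)-6-(3,3-dimethyloxiran-2-yl)-4-methylhex-1-en-4-yl]oxy}silane (epoxide epimers) | CC1(C)OC1CC[C@@](C)(O[Si](CC)(CC)CC)CC=C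
F5 | step 5 | (R)-4-methyl-4-[(triethylsilyl)oxy]hept-6-enal | O=CCC[C@@](C)(O[Si](CC)(CC)CC)CC=C
F6 | step 5 | ethyl (2E,6R)-2,6-dimethyl-6-[(triethylsilyl)oxy]nona-2,8-dienoate | CCOC(=O)/C(C)=C/CC[C@@](C)(O[Si](CC)(CC)CC)CC=C
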